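**Plan**
1. Numbering: furanone C1(=O)–C2H=C3–O–C10(CH3); C4 = CH(CH3); C5 = CH2; C6 = CH–O-acyl; butenolide C7 (β), C11 (α, bearing C13H2OH), C12 (=O), C8 (γ) =C9H. The retrosynthesis first trades the γ-ylidene butenolide for a 2,3,4-trisubstituted furan (C8–OH elimination, then furan + singlet oxygen).
2. It then cuts C1(=O)–C2H and O–C3 of the furanone together. This opens the furanone and the ten-membered carbocycle at once, to a furan with an α-hydroxy thioester arm and a terminal-alkyne arm.
3. Further cuts: the C6 ester, the C3–C4 bond (conjugate alkynylation), the C6 acyl–propenyl bond, and the furan ring (β-keto thioester + dihydroxyacetone).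
4. Forward order: furan ring, then the alkyne arm on the furan, then carbocycle and 3(2H)-furanone in one step, then furan to hydroxybutenolide, then C8=C9.
5. Enabling feature: O–C10(CH3)–C1(=O) is a tertiary α-hydroxy acyl unit and C2H=C3 a former terminal alkyne. C1–C2 is a ring bond of the ten-membered carbocycle and O–C3 spans that ring; the furan (masked butenolide, C7/C8) holds both arms cis.
6. Stereochemistry: C10 from (S)-citramalic acid; C4 by Rh-catalysed asymmetric conjugate alkynylation; C6 by CBS reduction; (E)-C8=C9 enforced by the ring; (E)-enoate by HWE.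

Key step: step 13

Remarks: 1,3-dihydroxyacetone is used as its commercial dimer, which reverts to the monomer on warming. In the furan intermediates C8, C7, C11 and C12 are furan C-2, C-3, C-4 and C-5. The hemiketal carbon C8 of 26 is expected as an epimer mixture and is left undefined; it is removed in step 15. "TBS" = tert-butyldimethylsilyl, "TIPS" = triisopropylsilyl.

**Step 1**
Reactants: 1 (S)-citramalic acid
Product: 2 2-[(4S)-2,2,4-trimethyl-5-oxo-1,3-dioxolan-4-yl]acetic acid
Conditions: Me2C(OMe)2, PPTS (cat.), CH2Cl2, rt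
Reagents that add atoms: 2,2-dimethoxypropane, COC(C)(C)OC
Why: Acid-catalysed transacetalisation closes the five-membered dioxolanone on the α-hydroxy acid rather than a six-membered ring on the β-carboxyl, masking the tertiary alcohol and the future acyl donor and leaving the other acid free, with the chiral-pool stereocentre untouched.

**Step 2**
Reactants: 2 2-[(4S)-2,2,4-trimethyl-5-oxo-1,3-dioxolan-4-yl]acetic acid; 3 Meldrum's acid
Product: 5 S-ethyl 3-oxo-4-[(4S)-2,2,4-trimethyl-5-oxo-1,3-dioxolan-4-yl]butanethioate, via acyl Meldrum's acid 4 (not isolated)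
Conditions: DCC, DMAP, CH2Cl2, 0 °C → rt; filter, acid wash; then EtSH (excess), toluene, 80 °C, sealed tube
Reagents that add atoms: ethanethiol, CCS
Why: Carbodiimide C-acylation of Meldrum's acid followed by thermolysis to the acylketene and its capture by the thiol is the standard two-carbon homologation of an acid to a β-keto thioester, and the neutral thiol does not open the dioxolanone.

**Step 3**
Reactants: 5 S-ethyl 3-oxo-4-[(4S)-2,2,4-trimethyl-5-oxo-1,3-dioxolan-4-yl]butanethioate; 6 1,3-dihydroxyacetone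
Product: 7 S-ethyl 4-(hydroxymethyl)-2-{[(4S)-2,2,4-trimethyl-5-oxo-1,3-dioxolan-4-yl]methyl}furan-3-carbothioate
Conditions: Sc(OTf)3 (10 mol %), 4 Å MS, MeCN, 50 °C
Reagents that add atoms: none
Why: García González-type furan annulation, in which Knoevenagel condensation of the doubly activated methylene with the ketone of dihydroxyacetone is followed by attack of the ketone enol oxygen on an allylic CH2OH and loss of water, should place the thioester at C-3 and CH2OH at C-4 and leave C-5 unsubstituted.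

**Step 4**
Reactants: 7 S-ethyl 4-(hydroxymethyl)-2-{[(4S)-2,2,4-trimethyl-5-oxo-1,3-dioxolan-4-yl]methyl}furan-3-carbothioate
Product: 8 S-ethyl 4-{[(tert-butyldimethylsilyl)oxy]methyl}-2-{[(4S)-2,2,4-trimethyl-5-oxo-1,3-dioxolan-4-yl]methyl}furan-3-carbothioate
Conditions: TBSCl, imidazole, CH2Cl2, 0 °C
Reagents that add atoms: tert-butyldimethylsilyl chloride, CC(C)(C)[Si](C)(C)Cl
Why: Standard silylation of the only free (primary) hydroxyl.

**Step 5**
Reactants: 8 S-ethyl 4-{[(tert-butyldimethylsilyl)oxy]methyl}-2-{[(4S)-2,2,4-trimethyl-5-oxo-1,3-dioxolan-4-yl]methyl}furan-3-carbothioate; 9 (E)-prop-1-en-1-ylboronic acid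
Product: 10 (2E)-1-[4-{[(tert-butyldimethylsilyl)oxy]methyl}-2-{[(4S)-2,2,4-trimethyl-5-oxo-1,3-dioxolan-4-yl]methyl}furan-3-yl]but-2-en-1-one
Conditions: Pd2(dba)3 (2.5 mol %), P(2-furyl)3 (10 mol %), CuTC (1.5 equiv), THF, 50 °C
Reagents that add atoms: none
Why: Liebeskind–Srogl coupling activates only the C–S bond under neutral conditions, so the thioester should become the (E)-propenyl ketone with retention of alkene geometry while the dioxolanone is left alone.

**Step 6**
Reactants: 10 (2E)-1-[4-{[(tert-butyldimethylsilyl)oxy]methyl}-2-{[(4S)-2,2,4-trimethyl-5-oxo-1,3-dioxolan-4-yl]methyl}furan-3-yl]but-2-en-1-one; 11 ethynyltriisopropylsilane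
Product: 12 (3S)-1-[4-{[(tert-butyldimethylsilyl)oxy]methyl}-2-{[(4S)-2,2,4-trimethyl-5-oxo-1,3-dioxolan-4-yl]methyl}furan-3-yl]-3-methyl-5-(triisopropylsilyl)pent-4-yn-1-one
Conditions: [Rh(OAc)(C2H4)2]2 (2.5 mol %), (R)-DTBM-SEGPHOS (6 mol %), 1,4-dioxane, 80 °C
Reagents that add atoms: none
Why: Rh(I)/bisphosphine-catalysed asymmetric conjugate alkynylation of a β-alkyl enone with a bulky silylacetylene sets the methyl-bearing centre (C4) as (S) under ligand control; the ligand antipode that delivers (S) is to be confirmed by correlation on the first run, both antipodes being available.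

**Step 7**
Reactants: 12 (3S)-1-[4-{[(tert-butyldimethylsilyl)oxy]methyl}-2-{[(4S)-2,2,4-trimethyl-5-oxo-1,3-dioxolan-4-yl]methyl}furan-3-yl]-3-methyl-5-(triisopropylsilyl)pent-4-yn-1-one
Product: 13 (1S,3S)-1-[4-{[(tert-butyldimethylsilyl)oxy]methyl}-2-{[(4S)-2,2,4-trimethyl-5-oxo-1,3-dioxolan-4-yl]methyl}furan-3-yl]-3-methyl-5-(triisopropylsilyl)pent-4-yn-1-ol
Conditions: (R)-Me-CBS (0.2 equiv), BH3·SMe2, THF, −30 °C; aq. NH4Cl
Reagents that add atoms: none
Why: Corey–Bakshi–Shibata reduction with the (R)-oxazaborolidine treats the hindered furyl group as the large substituent and should give the (S)-carbinol (C6) under catalyst control, independent of the remote methyl centre.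

**Step 8**
Reactants: 14 1-[(tert-butyldimethylsilyl)oxy]propan-2-one; 15 triethyl phosphonoacetate
Product: 16 ethyl (2E)-4-[(tert-butyldimethylsilyl)oxy]-3-methylbut-2-enoate
Conditions: NaH, THF, 0 °C → rt
Reagents that add atoms: none
Why: Horner–Wadsworth–Emmons olefination of the α-silyloxy ketone should give mainly the (E)-enoate (CH2OTBS trans to the ester), the minor (Z)-isomer being removable by chromatography.

**Step 9**
Reactants: 16 ethyl (2E)-4-[(tert-butyldimethylsilyl)oxy]-3-methylbut-2-enoate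
Product: 17 (2E)-4-[(tert-butyldimethylsilyl)oxy]-3-methylbut-2-enoic acid
Conditions: LiOH, THF/H2O, rt; then 1 M HCl to pH 4
Reagents that add atoms: lithium hydroxide, [Li+].[OH-]
Why: Ester saponification under conditions that a primary TBS ether tolerates, without change of alkene geometry.

**Step 10**
Reactants: 13 (1S,3S)-1-[4-{[(tert-butyldimethylsilyl)oxy]methyl}-2-{[(4S)-2,2,4-trimethyl-5-oxo-1,3-dioxolan-4-yl]methyl}furan-3-yl]-3-methyl-5-(triisopropylsilyl)pent-4-yn-1-ol; 17 (2E)-4-[(tert-butyldimethylsilyl)oxy]-3-methylbut-2-enoic acid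
Product: 19 (1S,3S)-1-[4-{[(tert-butyldimethylsilyl)oxy]methyl}-2-{[(4S)-2,2,4-trimethyl-5-oxo-1,3-dioxolan-4-yl]methyl}furan-3-yl]-3-methyl-5-(triisopropylsilyl)pent-4-yn-1-yl (2E)-4-[(tert-butyldimethylsilyl)oxy]-3-methylbut-2-enoate, via mixed anhydride 18 (not isolated)
Conditions: 2,4,6-Cl3C6H2COCl, Et3N, THF, 0 °C; then 13, DMAP, toluene, rt
Reagents that add atoms: none
Why: Yamaguchi esterification acylates the only free hydroxyl (the hindered secondary furyl carbinol) with retention at the carbinol carbon, and low temperature with DMAP catalysis should limit deconjugation of the enoate.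

**Step 11**
Reactants: 19 (1S,3S)-1-[4-{[(tert-butyldimethylsilyl)oxy]methyl}-2-{[(4S)-2,2,4-trimethyl-5-oxo-1,3-dioxolan-4-yl]methyl}furan-3-yl]-3-methyl-5-(triisopropylsilyl)pent-4-yn-1-yl (2E)-4-[(tert-butyldimethylsilyl)oxy]-3-methylbut-2-enoate
Product: 21 (1S,3S)-1-[4-{[(tert-butyldimethylsilyl)oxy]methyl}-2-{[(4S)-2,2,4-trimethyl-5-oxo-1,3-dioxolan-4-yl]methyl}furan-3-yl]-3-methylpent-4-yn-1-yl (2E)-4-[(tert-butyldimethylsilyl)oxy]-3-methylbut-2-enoate, via silver acetylide 20 (not isolated)
Conditions: AgF (1.5 equiv), MeCN, rt, dark; then 1 M HCl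
Reagents that add atoms: none
Why: Silver(I) fluoride cleaves the C(sp)–Si bond selectively through the silver acetylide, which is protonated on acidic work-up, and should leave the O-silyl ethers intact; it is done before any thioester is present because Ag(I) activates thioesters.

**Step 12**
Reactants: 21 (1S,3S)-1-[4-{[(tert-butyldimethylsilyl)oxy]methyl}-2-{[(4S)-2,2,4-trimethyl-5-oxo-1,3-dioxolan-4-yl]methyl}furan-3-yl]-3-methylpent-4-yn-1-yl (2E)-4-[(tert-butyldimethylsilyl)oxy]-3-methylbut-2-enoate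
Product: 22 S-ethyl (2S)-3-[3-{(1S,3S)-1-[(2E)-4-{[tert-butyldimethylsilyl]oxy}-3-methylbut-2-enoyl]oxy-3-methylpent-4-yn-1-yl}-4-{[(tert-butyldimethylsilyl)oxy]methyl}furan-2-yl]-2-hydroxy-2-methylpropanethioate (seco precursor)
Conditions: EtSH (3 equiv), DBU (0.1 equiv), THF, 0 °C
Reagents that add atoms: ethanethiol, CCS
Why: Thiolate acyl substitution opens the activated dioxolanone and the released hemiketal alkoxide loses acetone irreversibly, unveiling the tertiary alcohol and the thioester together, while the less electrophilic β,β-disubstituted enoate ester should not react at 0 °C.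

**Step 13**
Reactants: 22 seco α-hydroxy thioester / terminal alkyne
Product: 24 furan-fused 3(2H)-furanone macrocycle: (4S,6S,10S)-3,10-epoxy-1-oxo-ten-membered ring C1–C10 with C2=C3, furan on C7/C8 (O on C8, C12–H), C13–OTBS and the 6-O-[(2E)-4-(TBSO)-3-methylbut-2-enoyl] ester, via macrocyclic ynone 23 (not isolated)
Conditions: PdCl2(dppf) (10 mol %), P(2-furyl)3 (25 mol %), CuI (1.7 equiv), Et3N, DMF, 50 °C, syringe-pump addition to 1 mM, Ar; Et2NH added to the same flask if 23 persists
Reagents that add atoms: none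
Why: Proposed new method: Pd(0), helped by thiophilic Cu(I), inserts into the C(acyl)–S bond of the α-hydroxy thioester, the copper acetylide of the terminal alkyne transmetalates, and reductive elimination closes the ten-membered ring as ynone 23, whose tertiary hydroxyl then adds across the polarised triple bond (Cu/amine-promoted oxa-Michael) to give the 3(2H)-furanone. The closest known reactions are the intermolecular Pd/Cu coupling of thioesters with 1-alkynes to ynones (Fukuyama-type acyl Sonogashira) and the base- or metal-mediated cyclisation of α'-hydroxy ynones to 3(2H)-furanones; their union in a macrocyclising cascade is new. The ten-membered carbocycle closes by C(sp)–C(acyl) reductive elimination (a ten-membered ring tolerates one alkyne, as ten-membered enediynes show), and the furanone closes by a 5-endo-dig transannular O-attack that also creates the nine-membered oxa-bridge and releases the alkyne strain. No stereocentre is formed: C4, C6 and C10 are carried in, and the quaternary C10 cannot epimerise. The step needs ring closure over oligomerisation and Glaser dimerisation, which the furan (a built-in cis turn holding the two arms ortho), the gem-disubstituted carbinol, high dilution and exclusion of oxygen should secure. Acyl transfer to carbon and not to oxygen is secured by silyl protection of both primary alcohols, and only the β-alkyne carbon is within reach of the hydroxyl, which fixes the regiochemistry of O-addition.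

**Step 14**
Reactants: 24 furan-fused 3(2H)-furanone macrocycle
Product: 26 8-hydroxy-7(11)-en-8,12-olide (γ-hydroxybutenolide) bis-TBS ether, via furan endoperoxide 25 (not isolated)
Conditions: O2, TPP (cat.), hν (visible), i-Pr2NEt, CH2Cl2, −78 °C; cold oxalic acid quench
Reagents that add atoms: oxygen, O=O
Why: [4+2] cycloaddition of singlet oxygen to the electron-rich trisubstituted furan (the vinylogous-ester furanone and the enoate are inert), followed by base-induced Kornblum–DeLaMare fragmentation at the only C–H bridgehead (C12), should give the γ-hydroxybutenolide with the carbonyl at C12 and the hemiketal at C8.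

**Step 15**
Reactants: 26 γ-hydroxybutenolide bis-TBS ether
Product: 27 bis-TBS ether of the target (8E-ylidene butenolide)
Conditions: p-TsOH·H2O (10 mol %), 4 Å MS, toluene, 60 °C
Reagents that add atoms: none
Why: Acid-catalysed E1 dehydration of the tertiary hemiketal through the acyloxocarbenium ion can lose a proton only from C9, and the medium ring allows only the alkene with C7 and C10 cis, which is the (E)-ylidene butenolide of the target.

**Step 16**
Reactants: 27 bis-TBS ether of the target
Product: 28 target CNP0288314.1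
Conditions: HF·pyridine, pyridine/THF, 0 °C → rt
Reagents that add atoms: none
Why: Fluoride-mediated cleavage of the two primary TBS ethers under mildly acidic conditions should leave the enol lactone, the furanone and the enoate ester intact.

**Compound list**
1 | (S)-citramalic acid, (2S)-2-hydroxy-2-methylbutanedioic acid | OC(=O)C[C@](C)(O)C(=O)O | starting material
2 | 2-[(4S)-2,2,4-trimethyl-5-oxo-1,3-dioxolan-4-yl]acetic acid | OC(=O)C[C@]1(C)OC(C)(C)OC1=O | intermediate
3 | Meldrum's acid (2,2-dimethyl-1,3-dioxane-4,6-dione) | CC1(C)OC(=O)CC(=O)O1 | starting material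
4 | acyl Meldrum's acid (enol form) of 2 | CC1(C)OC(=O)C(=C(O)C[C@]2(C)OC(C)(C)OC2=O)C(=O)O1 | intermediate
5 | S-ethyl 3-oxo-4-[(4S)-2,2,4-trimethyl-5-oxo-1,3-dioxolan-4-yl]butanethioate | CCSC(=O)CC(=O)C[C@]1(C)OC(C)(C)OC1=O | intermediate
6 | 1,3-dihydroxyacetone | OCC(=O)CO | starting material
7 | S-ethyl 4-(hydroxymethyl)-2-{[(4S)-2,2,4-trimethyl-5-oxo-1,3-dioxolan-4-yl]methyl}furan-3-carbothioate | CCSC(=O)c1c(C[C@]2(C)OC(C)(C)OC2=O)occ1CO | intermediate
8 | TBS ether of 7 | CCSC(=O)c1c(C[C@]2(C)OC(C)(C)OC2=O)occ1CO[Si](C)(C)C(C)(C)C | intermediate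
9 | (E)-prop-1-en-1-ylboronic acid | C/C=C/B(O)O | starting material
10 | (2E)-1-[4-(TBSO-methyl)-2-{[(4S)-2,2,4-trimethyl-5-oxo-1,3-dioxolan-4-yl]methyl}furan-3-yl]but-2-en-1-one | C/C=C/C(=O)c1c(C[C@]2(C)OC(C)(C)OC2=O)occ1CO[Si](C)(C)C(C)(C)C | intermediate
11 | ethynyltriisopropylsilane | C#C[Si](C(C)C)(C(C)C)C(C)C | starting material
12 | (3S)-β-alkynyl ketone (3-methyl-5-TIPS-pent-4-yn-1-one on furan C-3) | O=C(C[C@H](C)C#C[Si](C(C)C)(C(C)C)C(C)C)c1c(C[C@]2(C)OC(C)(C)OC2=O)occ1CO[Si](C)(C)C(C)(C)C | intermediate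
13 | (1S,3S)-alcohol | O[C@@H](C[C@H](C)C#C[Si](C(C)C)(C(C)C)C(C)C)c1c(C[C@]2(C)OC(C)(C)OC2=O)occ1CO[Si](C)(C)C(C)(C)C | intermediate
14 | 1-[(tert-butyldimethylsilyl)oxy]propan-2-one | CC(=O)CO[Si](C)(C)C(C)(C)C | starting material
15 | triethyl phosphonoacetate | CCOC(=O)CP(=O)(OCC)OCC | starting material
16 | ethyl (2E)-4-[(tert-butyldimethylsilyl)oxy]-3-methylbut-2-enoate | C/C(=C\C(=O)OCC)CO[Si](C)(C)C(C)(C)C | intermediate
17 | (2E)-4-[(tert-butyldimethylsilyl)oxy]-3-methylbut-2-enoic acid | C/C(=C\C(=O)O)CO[Si](C)(C)C(C)(C)C | intermediate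
18 | mixed anhydride of 17 with 2,4,6-trichlorobenzoic acid | C/C(=C\C(=O)OC(=O)c1c(Cl)cc(Cl)cc1Cl)CO[Si](C)(C)C(C)(C)C | intermediate
19 | (1S,3S)-ester, TIPS-alkyne, dioxolanone | C/C(=C\C(=O)O[C@@H](C[C@H](C)C#C[Si](C(C)C)(C(C)C)C(C)C)c1c(C[C@]2(C)OC(C)(C)OC2=O)occ1CO[Si](C)(C)C(C)(C)C)CO[Si](C)(C)C(C)(C)C | intermediate
20 | silver acetylide of 21 | C/C(=C\C(=O)O[C@@H](C[C@H](C)C#C[Ag])c1c(C[C@]2(C)OC(C)(C)OC2=O)occ1CO[Si](C)(C)C(C)(C)C)CO[Si](C)(C)C(C)(C)C | intermediate
21 | (1S,3S)-ester, terminal alkyne, dioxolanone | C/C(=C\C(=O)O[C@@H](C[C@H](C)C#C)c1c(C[C@]2(C)OC(C)(C)OC2=O)occ1CO[Si](C)(C)C(C)(C)C)CO[Si](C)(C)C(C)(C)C | intermediate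
22 | seco precursor: (2S)-α-hydroxy S-ethyl thioester with terminal alkyne | C/C(=C\C(=O)O[C@@H](C[C@H](C)C#C)c1c(C[C@](C)(O)C(=O)SCC)occ1CO[Si](C)(C)C(C)(C)C)CO[Si](C)(C)C(C)(C)C | intermediate
23 | furan-fused ten-membered α'-hydroxy ynone (4S,6S,10S) | C/C(=C\C(=O)O[C@H]1C[C@H](C)C#CC(=O)[C@@](C)(O)Cc2occ(CO[Si](C)(C)C(C)(C)C)c21)CO[Si](C)(C)C(C)(C)C | intermediate
24 | furan-fused 3(2H)-furanone macrocycle (4S,6S,10S) | C/C(=C\C(=O)O[C@H]1C[C@H](C)C2=CC(=O)[C@@](C)(O2)Cc2occ(CO[Si](C)(C)C(C)(C)C)c21)CO[Si](C)(C)C(C)(C)C | intermediate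
25 | furan endoperoxide of 24 (C8/C12 peroxide bridge) | C/C(=C\C(=O)O[C@H]1C[C@H](C)C2=CC(=O)[C@@](C)(O2)CC24OOC(O2)C(CO[Si](C)(C)C(C)(C)C)=C41)CO[Si](C)(C)C(C)(C)C | intermediate
26 | 8-hydroxy-7(11)-en-8,12-olide, bis-TBS ether (C8 epimers) | C/C(=C\C(=O)O[C@H]1C[C@H](C)C2=CC(=O)[C@@](C)(O2)CC2(O)OC(=O)C(CO[Si](C)(C)C(C)(C)C)=C21)CO[Si](C)(C)C(C)(C)C | intermediate
27 | bis-TBS ether of the target | C/C(=C\C(=O)O[C@H]1C[C@H](C)C2=CC(=O)[C@](C)(/C=C3/OC(=O)C(CO[Si](C)(C)C(C)(C)C)=C31)O2)CO[Si](C)(C)C(C)(C)C | intermediate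
28 | CNP0288314.1: (4S,6S,10S,8E)-3,10-epoxy-13-hydroxy-1-oxogermacra-2,7(11),8-trien-8,12-olide 6-O-[(2E)-4-hydroxy-3-methylbut-2-enoate] | C/C(=C\C(=O)O[C@H]1C[C@H](C)C2=CC(=O)[C@](C)(/C=C3/OC(=O)C(CO)=C31)O2)CO | target

**Step count**
Total: 16 steps. Longest linear sequence: 14 steps (steps 1–7 and 10–16, from (S)-citramalic acid).

**Steps most likely to fail**

1. Step 13 (proposed new method). Oligomerisation or Glaser dimerisation may outrun ring closure, the acyl–palladium species may decarbonylate, or the strained ynone may decompose before the hydroxyl adds. The fallback builds the same ring by stepwise, known chemistry and sets out from 19. Thiolysis as in step 12 gives the TIPS-alkyne α-hydroxy thioester F1. Fukuyama reduction (Et3SiH, Pd/C, acetone) gives the α-hydroxy aldehyde F2, which has no α-hydrogen and cannot epimerise. AgF/NIS in MeCN converts the silylalkyne directly into the iodoalkyne aldehyde F3. Nozaki–Hiyama–Kishi cyclisation (CrCl2, cat. NiCl2, THF, high dilution) closes the ten-membered ring as the macrocyclic propargylic diol F4. Dess–Martin oxidation of the secondary alcohol then gives ynone 23, now isolated, and AuCl3 (cat.) or Et2NH cyclises it to 24, where the route is rejoined.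

2. Step 3. The dioxolanone may hydrolyse or the thioester may solvolyse under Lewis acid and released water, or Knoevenagel condensation at the ketone of dihydroxyacetone may be too slow. The fallback is an alkylative Feist–Bénary annulation and sets out from 5. Treatment with 1,3-dichloroacetone in pyridine, then TsOH to dehydrate the hydroxydihydrofuran, gives the 4-(chloromethyl)furan F5. Caesium formate in DMF gives the formate ester F6. Brief KHCO3/MeOH at 0 °C removes the formyl group and returns to 7.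

3. Step 14. The amine may open the hydroxybutenolide to its keto-carboxylate, which can then lose the furanone oxygen by β-elimination (retro-oxa-Michael) and scramble C10. The fallback avoids amine base and sets out from 24. NBS/NaHCO3 in aqueous acetone at −20 °C opens the furan oxidatively to the (Z)-keto-enal F7. Pinnick oxidation (NaClO2, NaH2PO4, 2-methyl-2-butene) of the aldehyde under acidic buffer closes the pseudo-acid and returns to 26.

**Further compounds**
F1 | step 13 | TIPS-alkyne (2S)-α-hydroxy S-ethyl thioester | C/C(=C\C(=O)O[C@@H](C[C@H](C)C#C[Si](C(C)C)(C(C)C)C(C)C)c1c(C[C@](C)(O)C(=O)SCC)occ1CO[Si](C)(C)C(C)(C)C)CO[Si](C)(C)C(C)(C)C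
F2 | step 13 | TIPS-alkyne (2S)-α-hydroxy aldehyde | C/C(=C\C(=O)O[C@@H](C[C@H](C)C#C[Si](C(C)C)(C(C)C)C(C)C)c1c(C[C@](C)(O)C=O)occ1CO[Si](C)(C)C(C)(C)C)CO[Si](C)(C)C(C)(C)C
F3 | step 13 | iodoalkyne (2S)-α-hydroxy aldehyde | C/C(=C\C(=O)O[C@@H](C[C@H](C)C#CI)c1c(C[C@](C)(O)C=O)occ1CO[Si](C)(C)C(C)(C)C)CO[Si](C)(C)C(C)(C)C
F4 | step 13 | furan-fused ten-membered propargylic diol (C1 epimers) | C/C(=C\C(=O)O[C@H]1C[C@H](C)C#CC(O)[C@@](C)(O)Cc2occ(CO[Si](C)(C)C(C)(C)C)c21)CO[Si](C)(C)C(C)(C)C
F5 | step 3 | S-ethyl 4-(chloromethyl)-2-{[(4S)-2,2,4-trimethyl-5-oxo-1,3-dioxolan-4-yl]methyl}furan-3-carbothioate | CCSC(=O)c1c(C[C@]2(C)OC(C)(C)OC2=O)occ1CCl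
F6 | step 3 | S-ethyl 4-[(formyloxy)methyl]-2-{[(4S)-2,2,4-trimethyl-5-oxo-1,3-dioxolan-4-yl]methyl}furan-3-carbothioate | CCSC(=O)c1c(C[C@]2(C)OC(C)(C)OC2=O)occ1COC=O
F7 | step 14 | (Z)-8-oxo-12-al macrocycle (ring-opened furan), bis-TBS ether | C/C(=C\C(=O)O[C@H]1C[C@H](C)C2=CC(=O)[C@@](C)(O2)CC(=O)/C1=C(\C=O)CO[Si](C)(C)C(C)(C)C)CO[Si](C)(C)C(C)(C)C
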